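Among flasks with equal charges of coupling partner, second substrate and third substrate, which keeps the most target per starting material charged?

| flask | starting material | coupling partner | second substrate | third substrate | remark | time |
|---|---|---|---|---|---|---|
| Wednesday's | 0.18 mM | 0.60 mM | 0.50 mM | 0.25 mM | run made earlier |  |
| Sunday's | 1.3 mM | 0.60 mM | 0.50 mM | 0.25 mM | run made earlier |  |
| birch | 0.80 mM | 0.600 mM | 0.500 mM | 0.250 mM |  | 6.0 min |
| ash | 0.50 mM | 0.600 mM | 0.500 mM | 0.250 mM |  | 6.0 min |
| alder | 2.0 mM | 0.600 mM | 0.500 mM | 0.250 mM |  | 6.0 min |
| oak | 0.30 mM | 0.600 mM | 0.500 mM | 0.250 mM |  | 6.0 min |

- the flasks by amount of target, in percent of the starting material charged, highest first, at 6.0 min (birch / ash / alder / oak)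
- the same order at 25 min (birch / ash / alder / oak)
- the amount of target, in percent of the starting material charged of the flask you put first, at 6.0 min
- the amount of target, in percent of the starting material charged of the flask you put last, at 6.0 min

| run | time / min | target / % | starting material / % |
|---|---|---|---|
| Wednesday's | 0.417 | 22.2 | 77.5 |
| Wednesday's | 1.00 | 25.6 | 74.9 |
| Wednesday's | 2.00 | 25.5 | 75.0 |
| Wednesday's | 3.00 | 25.5 | 74.2 |
| Sunday's | 0.417 | 15.2 | 84.5 |
| Sunday's | 1.00 | 17.0 | 84.3 |
| Sunday's | 2.00 | 16.1 | 83.4 |
| Sunday's | 3.00 | 15.3 | 83.8 |

(readings scatter by 0.5 percentage points)

- the analysis behind the earlier runs scatters by 0.5 percentage points, standard deviation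

The bench rule says that a reagent charged in excess finishes its partner. Wednesday's run has 3.33 equivalents of coupling partner, so the rule promises full conversion. Yet starting material reads 74.2 % at 3.00 min, and the target read then accounts for 0.0459 mM of the 0.60 mM of coupling partner. The rule stops working once coupling partner is counted against every substrate: the ratio c(coupling partner) / (c(starting material) + c(second substrate) + c(third substrate)) is 0.645 in Wednesday's run, below one. I therefore take coupling partner as the limiting reagent and write its balance. I take target's share of the coupling partner as c(starting material) / (c(starting material) + C), and dividing by c(starting material) gives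

Y = c(coupling partner) / (c(starting material) + C)

Here Y is the plateau yield, and C is the rival charge: the amount of starting material that would pull on coupling partner as hard as its rivals together.

Wednesday's last readings average 25.5 %, so C = 2.17 mM.

Sunday's average 16.1 %, so C = 2.42 mM.

C drifts between these runs, so I use the nearer run for each flask:

oak: Y = 24.3 %

alder: Y = 13.6 %

In this reckoning Y falls as starting material rises, with coupling partner, second substrate and third substrate held at their charges. From 1.00 min to 3.00 min, Wednesday's target reads 25.6 % and then 25.5 %, while Sunday's slips from 17.0 % to 15.3 % with its starting material at 84.3 % and then 83.8 %. I carry the plateau to both asked times, so my order is the same at both.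

The forecast gives oak > ash > birch > alder at 6.0 min and oak > ash > birch > alder at 25 min, with 23 % first and 11.5 % last, on the view that “the second and third substrates compete for the coupling partner”. Both values lie lower than mine.

The flasks give oak > ash > birch > alder at 6.0 min and oak > ash > birch > alder at 25 min, with 24.2 % for oak and 13.2 % for alder.

    starting material + coupling partner → target (k = 55.4 L mol⁻¹ s⁻¹)
    second substrate + coupling partner → second product (k = 112 L mol⁻¹ s⁻¹)
    third substrate + coupling partner → third product (k = 349 L mol⁻¹ s⁻¹)
    2 coupling partner → homo dimer (k = 44.7 L mol⁻¹ s⁻¹)

Read back through Y, oak's result gives C = 2.18 mM, and Wednesday's readings gave 2.17 mM. In oak, the third substrate's half-life by its own step, with the other concentrations as charged, is 0.055 min, 6.30 times shorter than the 0.35 min of starting material. At 6.00 min, oak holds 0 % of its coupling partner and 75.8 % of its starting material. The neighbour of oak charged with 1.5 mM of coupling partner has a ratio of coupling partner to all substrates of 1.43, above one. There Y with C = 2.17 mM gives 60.7 %, and the computed flask gives 60.8 %.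

(The runs are calculated for an exercise.)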